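**Retrosynthetic overview**

1. Target 32 ⇐ isoxazoline-bridged lactone 30: the β-ketol C1(=O)–C2–C3(OH) is stored as the ring C1=N–O–C3 (a ring not in the target) and released last by N–O cleavage, after the isovalerate is placed on O8.
2. Key cut, C6–C7 and O6–C12 together: Cr(II) intramolecular 2-(methoxycarbonyl)allylation/lactonisation of seco Z-enal bromide 24 closes the ten-membered carbocycle C1–C10 and the trans-fused α-methylene-γ-lactone (O–C6–C7–C11–C12) in one operation and sets C6/C7 from C8.
3. Seco chain: C11–C13 by vinylalumination/SN2′ bromination at the C7 aldehyde; isoxazoline from aldol adduct 15 (C2–C3 bond, Z-C4=C5 from a Still–Gennari enal) by oxime Mitsunobu closure with inversion at C3.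
4. C10 from (R)-linalool (vinyl becomes C1/C2 by Wacker oxidation, prenyl end cleaved to C7); C8 by proline-catalysed α-aminoxylation.
5. Ring order: isoxazoline → carbocycle + lactone (step 18) → isoxazoline opened.

Key step: step 18

Remark: atom labels C1–C15 are the germacranolide positions of the target (ring C1–C10; C11(=C13)–C12(=O)–O–C6; C14 on C10; C15 on C4); aldehyde 1 and phosphonate 2 are taken as catalogue compounds.

**Route**

Step 1
Reactants: 1 2-[(4-methoxybenzyl)oxy]acetaldehyde; 2 ethyl 2-[bis(2,2,2-trifluoroethoxy)phosphoryl]propanoate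
Product: 3 ethyl (Z)-4-[(4-methoxybenzyl)oxy]-2-methylbut-2-enoate
Conditions: KHMDS, 18-crown-6, THF, −78 °C
Reagents that add atoms: none
Why: Still–Gennari Horner–Wadsworth–Emmons olefination, in which the electron-poor trifluoroethyl phosphonate with a crown-sequestered potassium counter-ion collapses from the kinetic adduct and should give the Z-trisubstituted ester, fixing the C4=C5 geometry (C3 and C6 cis) of the target.

Step 2
Reactants: 3 ethyl (Z)-4-[(4-methoxybenzyl)oxy]-2-methylbut-2-enoate
Product: 4 (Z)-4-[(4-methoxybenzyl)oxy]-2-methylbut-2-en-1-ol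
Conditions: DIBAL-H (2.2 equiv), CH2Cl2, −78 °C
Reagents that add atoms: none
Why: DIBAL-H 1,2-reduction of an enoate to the allylic alcohol leaves the PMB ether and the olefin geometry untouched.

Step 3
Reactants: 4 (Z)-4-[(4-methoxybenzyl)oxy]-2-methylbut-2-en-1-ol
Product: 5 (Z)-4-[(4-methoxybenzyl)oxy]-2-methylbut-2-enal
Conditions: MnO2, CH2Cl2, rt
Reagents that add atoms: none
Why: Allylic oxidation with manganese dioxide is neutral and heterogeneous, so the Z-enal (C3 aldehyde) should form without isomerisation.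

Step 4
Reactants: 6 (R)-(−)-linalool
Product: 7 (R)-linalool triethylsilyl ether
Conditions: TESOTf, 2,6-lutidine, CH2Cl2, 0 °C
Reagents that add atoms: triethylsilyl trifluoromethanesulfonate, CC[Si](CC)(CC)OS(=O)(=O)C(F)(F)F
Why: Silyl triflate silylation of the tertiary allylic alcohol frees the later aldehyde from lactol formation; the C10 stereocentre is taken unchanged from the chiral pool.

Step 5
Reactants: 7 (R)-linalool triethylsilyl ether
Product: 8 (4R)-4-methyl-4-(triethylsilyloxy)hex-5-enal
Conditions: O3, CH2Cl2/pyridine, −78 °C (indicator end point); then Me2S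
Reagents that add atoms: ozone, [O-][O+]=O
Why: Chemoselective ozonolysis, in which the electron-rich trisubstituted olefin reacts far faster than the hindered monosubstituted vinyl group, gives the C7 aldehyde after reductive work-up.

Step 6
Reactants: 8 (4R)-4-methyl-4-(triethylsilyloxy)hex-5-enal
Product: 10 (2R,4R)-2-(anilinooxy)-4-methyl-4-(triethylsilyloxy)hex-5-en-1-ol, via α-aminoxy aldehyde 9 (not isolated)
Conditions: PhNO, L-proline (20 mol%), DMSO, rt; then NaBH4, MeOH, 0 °C
Reagents that add atoms: nitrosobenzene, O=Nc1ccccc1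
Why: Proline-catalysed α-aminoxylation (enamine catalysis), in which the L-proline enamine attacks the acid-activated nitroso oxygen on one face, should set C8 as (R) under catalyst control regardless of the remote C10 centre, and the in situ borohydride reduction protects the labile α-oxy aldehyde.

Step 7
Reactants: 10 (2R,4R)-2-(anilinooxy)-4-methyl-4-(triethylsilyloxy)hex-5-en-1-ol
Product: 11 (2R,4R)-4-methyl-4-(triethylsilyloxy)hex-5-ene-1,2-diol
Conditions: CuSO4·5H2O (0.3 equiv), MeOH, 0 °C to rt
Reagents that add atoms: none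
Why: Copper(II)-catalysed N–O cleavage of the O-alkyl-N-arylhydroxylamine releases the diol without touching the vinyl group or the tertiary silyl ether.

Step 8
Reactants: 11 (2R,4R)-4-methyl-4-(triethylsilyloxy)hex-5-ene-1,2-diol
Product: 12 (3R,5R)-3-methyl-3,5,6-tris(triethylsilyloxy)hex-1-ene
Conditions: TESCl, imidazole, DMAP (cat.), CH2Cl2, 0 °C to rt
Reagents that add atoms: chlorotriethylsilane, CC[Si](CC)(CC)Cl
Why: Standard silylation of the primary (O7) and secondary (O8) hydroxyls gives one protecting-group type that can later be differentiated by position.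

Step 9
Reactants: 12 (3R,5R)-3-methyl-3,5,6-tris(triethylsilyloxy)hex-1-ene
Product: 13 (3R,5R)-3-methyl-3,5,6-tris(triethylsilyloxy)hexan-2-one
Conditions: PdCl2 (cat.), Cu(OAc)2, O2, DMA/H2O, rt
Reagents that add atoms: water, O
Why: Tsuji–Wacker oxidation (Markovnikov hydroxypalladation, β-hydride elimination) of the only olefin gives the C1 methyl ketone, and the copper acetate variant keeps the medium near neutral so the silyl ethers should survive.

Step 10
Reactants: 13 (3R,5R)-3-methyl-3,5,6-tris(triethylsilyloxy)hexan-2-one; 5 (Z)-4-[(4-methoxybenzyl)oxy]-2-methylbut-2-enal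
Product: 15 (2Z,4S,7R,9R)-4-hydroxy-1-[(4-methoxybenzyl)oxy]-3,7-dimethyl-7,9,10-tris(triethylsilyloxy)dec-2-en-6-one, via boron enolate 14 (not isolated)
Conditions: Ipc2BCl (whichever enantiomer delivers 15), Et3N, Et2O, 0 °C; then 5, −78 to −20 °C; H2O2, pH 7 buffer, MeOH
Reagents that add atoms: none
Why: Paterson boron aldol reaction, in which the ketone can enolise only at its methyl group (C2) and the isopinocampheyl ligands of the chosen enantiomer are expected to direct addition to the si face of enal 5, giving the (S)-carbinol at C3 that the next inversion requires.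

Step 11
Reactants: 15 (2Z,4S,7R,9R)-4-hydroxy-1-[(4-methoxybenzyl)oxy]-3,7-dimethyl-7,9,10-tris(triethylsilyloxy)dec-2-en-6-one
Product: 16 (E)-oxime of 15
Conditions: NH2OH·HCl, pyridine, EtOH, 40 °C
Reagents that add atoms: hydroxylamine hydrochloride, NO.Cl
Why: Oxime condensation at the C1 ketone should place the N–OH anti to the quaternary C10 and therefore syn to C2, the geometry needed for ring closure onto C3.

Step 12
Reactants: 16 (E)-oxime of 15
Product: 17 (5R)-5-[(Z)-4-[(4-methoxybenzyl)oxy]but-2-en-2-yl]-3-[(2R,4R)-2,4,5-tris(triethylsilyloxy)pentan-2-yl]-4,5-dihydroisoxazole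
Conditions: PPh3, DIAD, THF, 0 °C to rt
Reagents that add atoms: none
Why: Intramolecular Mitsunobu O-alkylation of the oxime (5-exo-tet SN2) closes the isoxazoline with inversion at C3, which installs the (3R) C–O configuration of the target and masks the C1 carbonyl and O3 in one ring.

Step 13
Reactants: 17 (5R)-5-[(Z)-4-[(4-methoxybenzyl)oxy]but-2-en-2-yl]-3-[(2R,4R)-2,4,5-tris(triethylsilyloxy)pentan-2-yl]-4,5-dihydroisoxazole
Product: 18 (2R,4R)-4-[(5R)-5-[(Z)-4-[(4-methoxybenzyl)oxy]but-2-en-2-yl]-4,5-dihydroisoxazol-3-yl]-2,4-bis(triethylsilyloxy)pentanal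
Conditions: (COCl)2, DMSO, CH2Cl2, −78 to −30 °C; then Et3N
Reagents that add atoms: none
Why: Swern oxidation applied directly to the silyl ether, in which the chlorosulfonium reagent cleaves only the unhindered primary O–SiEt3 bond and oxidises C7 to the aldehyde while the secondary and tertiary silyl ethers remain.

Step 14
Reactants: 18 (2R,4R)-4-[(5R)-5-[(Z)-4-[(4-methoxybenzyl)oxy]but-2-en-2-yl]-4,5-dihydroisoxazol-3-yl]-2,4-bis(triethylsilyloxy)pentanal; 19 methyl propiolate
Product: 21 methyl (4R,6R)-3-hydroxy-6-[(5R)-5-[(Z)-4-[(4-methoxybenzyl)oxy]but-2-en-2-yl]-4,5-dihydroisoxazol-3-yl]-2-methylidene-4,6-bis(triethylsilyloxy)heptanoate (C7 carbinol epimers), via vinylalane 20 (not isolated)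
Conditions: 19, DIBAL-H, HMPA, THF, 0 °C; then 18, 0 °C to rt
Reagents that add atoms: none
Why: Vinylalumination (hydroalumination of the propiolate to the α-aluminated acrylate, then carbonyl addition) gives the Morita–Baylis–Hillman-type adduct quickly and without base-induced epimerisation at C8; the new C7 carbinol centre is inconsequential because C7 becomes sp2 in the next step.

Step 15
Reactants: 21 methyl (4R,6R)-3-hydroxy-6-[(5R)-5-[(Z)-4-[(4-methoxybenzyl)oxy]but-2-en-2-yl]-4,5-dihydroisoxazol-3-yl]-2-methylidene-4,6-bis(triethylsilyloxy)heptanoate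
Product: 22 methyl (2Z,4R,6R)-2-(bromomethyl)-6-[(5R)-5-[(Z)-4-[(4-methoxybenzyl)oxy]but-2-en-2-yl]-4,5-dihydroisoxazol-3-yl]-4,6-bis(triethylsilyloxy)hept-2-enoate
Conditions: NBS, Me2S, CH2Cl2, 0 °C to rt
Reagents that add atoms: N-bromosuccinimide, O=C1CCC(=O)N1Br
Why: Corey–Kim-type activation of the allylic alcohol as an alkoxysulfonium salt and SN2′ attack of bromide at C13 give the rearranged primary allylic bromide with the conjugated Z-enoate under non-acidic conditions.

Step 16
Reactants: 22 methyl (2Z,4R,6R)-2-(bromomethyl)-6-[(5R)-5-[(Z)-4-[(4-methoxybenzyl)oxy]but-2-en-2-yl]-4,5-dihydroisoxazol-3-yl]-4,6-bis(triethylsilyloxy)hept-2-enoate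
Product: 23 methyl (2Z,4R,6R)-2-(bromomethyl)-6-[(5R)-5-[(Z)-4-hydroxybut-2-en-2-yl]-4,5-dihydroisoxazol-3-yl]-4,6-bis(triethylsilyloxy)hept-2-enoate
Conditions: DDQ, CH2Cl2/pH 7 buffer, 0 °C
Reagents that add atoms: none
Why: Oxidative PMB ether cleavage with DDQ (benzylic hydride abstraction, hydrolysis of the oxocarbenium ion) is orthogonal to the silyl ethers, the allylic bromide and the isoxazoline.

Step 17
Reactants: 23 methyl (2Z,4R,6R)-2-(bromomethyl)-6-[(5R)-5-[(Z)-4-hydroxybut-2-en-2-yl]-4,5-dihydroisoxazol-3-yl]-4,6-bis(triethylsilyloxy)hept-2-enoate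
Product: 24 methyl (2Z,4R,6R)-2-(bromomethyl)-6-[(5R)-5-[(Z)-4-oxobut-2-en-2-yl]-4,5-dihydroisoxazol-3-yl]-4,6-bis(triethylsilyloxy)hept-2-enoate (seco aldehyde)
Conditions: MnO2, CH2Cl2, rt
Reagents that add atoms: none
Why: Manganese dioxide oxidises only the primary allylic alcohol and should deliver the C6 Z-enal without disturbing the allylic bromide.

Step 18
Reactants: 24 methyl (2Z,4R,6R)-2-(bromomethyl)-6-[(5R)-5-[(Z)-4-oxobut-2-en-2-yl]-4,5-dihydroisoxazol-3-yl]-4,6-bis(triethylsilyloxy)hept-2-enoate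
Product: 27 bis-TES isoxazoline-bridged macrolactone (C1=N–O–C3 bridge; ten-membered ring C1–C10; trans-fused 12,6-olide; C3/C6/C7/C8/C10 as in 32), via allylchromium species 25 (not isolated), via hydroxy ester 26 (not isolated)
Conditions: CrCl2 (10 equiv), DMF, 25 °C, slow addition of 24 (final 2 mM); aq. NH4Cl; then cat. PPTS, CH2Cl2
Reagents that add atoms: none
Why: Chromium(II) inserts into the allylic C–Br bond of 24 to give the 2-(methoxycarbonyl)allylchromium(III) species 25, whose γ-carbon C7 adds to the Z-enal carbon C6 through a chair-like six-membered Cr–O transition state (intramolecular Nozaki–Hiyama/Barbier allylation, the reaction type used to close ten-membered germacranolide rings from seco (bromomethyl)acrylate aldehydes), and the C6 alkoxide of 26 then acylates C12 with loss of methanol. The carbocycle C1–C10 closes in the 10-exo-trig mode at the aldehyde and the lactone O–C6–C7–C11–C12 in the 5-exo-trig mode at the ester. C6 and C7 are set together: the anti (6,7-trans) relationship should follow from the transition state in which both ring branches (C5 on the aldehyde, C8 on the allyl terminus) are equatorial, the arrangement that the eight-atom tether can span without transannular strain, and the sense relative to C8 from allylic 1,3-strain, which holds H8 in the enoate plane, places the C8–C9 tether anti to the forming bond and turns the OSiEt3 group outward. The step needs aldehyde-over-ketone, ten-ring-over-five-ring and single-lactone selectivity: the C1 carbonyl, which would otherwise be allylated in a fast 5-exo closure, is locked in the isoxazoline, the aldehyde is the only free electrophile, and the silyl ether on O8 leaves O6 as the only oxygen able to lactonise and is a poor leaving group for 1,4-elimination of the allylmetal. High dilution suppresses oligomerisation, and Cr(II) at room temperature should neither cleave the isoxazoline N–O bond nor isomerise the Z-enal.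

Step 19
Reactants: 27 bis-TES isoxazoline-bridged macrolactone
Product: 28 isoxazoline-bridged macrolactone 8,10-diol
Conditions: HF·pyridine, pyridine, THF, 0 °C to rt
Reagents that add atoms: none
Why: Fluoride-mediated desilylation under buffered conditions removes the secondary (O8) and tertiary (O10) triethylsilyl groups without opening the lactone or the isoxazoline.

Step 20
Reactants: 28 isoxazoline-bridged macrolactone 8,10-diol; 29 isovaleric anhydride
Product: 30 isoxazoline-bridged macrolactone 8-isovalerate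
Conditions: 29, DMAP (cat.), Et3N, CH2Cl2, rt
Reagents that add atoms: none
Why: DMAP-catalysed acylation esterifies the only secondary hydroxyl (O8), because the tertiary O10 hydroxyl is inert and O3 is still held in the isoxazoline.

Step 21
Reactants: 30 isoxazoline-bridged macrolactone 8-isovalerate
Product: 32 target CNP0406522.1, via β-hydroxy imine 31 (not isolated)
Conditions: Mo(CO)6, MeCN/H2O, 80 °C
Reagents that add atoms: water, O
Why: Molybdenum hexacarbonyl-mediated reductive N–O cleavage of the isoxazoline gives the β-hydroxy imine, whose in situ hydrolysis releases the C1 ketone and the C3 hydroxyl with retention at C3, under conditions that do not hydrogenate the exocyclic methylene or the C4=C5 olefin.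

**Compound list**

1 | 2-[(4-methoxybenzyl)oxy]acetaldehyde | COc1ccc(COCC=O)cc1 | starting material
2 | ethyl 2-[bis(2,2,2-trifluoroethoxy)phosphoryl]propanoate | CCOC(=O)C(C)P(=O)(OCC(F)(F)F)OCC(F)(F)F | starting material
3 | ethyl (Z)-4-[(4-methoxybenzyl)oxy]-2-methylbut-2-enoate | CCOC(=O)/C(C)=C\COCc1ccc(OC)cc1 | intermediate
4 | (Z)-4-[(4-methoxybenzyl)oxy]-2-methylbut-2-en-1-ol | OC/C(C)=C\COCc1ccc(OC)cc1 | intermediate
5 | (Z)-4-[(4-methoxybenzyl)oxy]-2-methylbut-2-enal | O=C/C(C)=C\COCc1ccc(OC)cc1 | intermediate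
6 | (R)-(−)-linalool | C=C[C@](C)(O)CCC=C(C)C | starting material
7 | (R)-linalool triethylsilyl ether | C=C[C@](C)(O[Si](CC)(CC)CC)CCC=C(C)C | intermediate
8 | (4R)-4-methyl-4-(triethylsilyloxy)hex-5-enal | C=C[C@](C)(O[Si](CC)(CC)CC)CCC=O | intermediate
9 | (2R,4R)-2-(anilinooxy)-4-methyl-4-(triethylsilyloxy)hex-5-enal (not isolated) | C=C[C@](C)(O[Si](CC)(CC)CC)C[C@@H](ONc1ccccc1)C=O | intermediate
10 | (2R,4R)-2-(anilinooxy)-4-methyl-4-(triethylsilyloxy)hex-5-en-1-ol | C=C[C@](C)(O[Si](CC)(CC)CC)C[C@@H](ONc1ccccc1)CO | intermediate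
11 | (2R,4R)-4-methyl-4-(triethylsilyloxy)hex-5-ene-1,2-diol | C=C[C@](C)(O[Si](CC)(CC)CC)C[C@@H](O)CO | intermediate
12 | (3R,5R)-3-methyl-3,5,6-tris(triethylsilyloxy)hex-1-ene | C=C[C@](C)(O[Si](CC)(CC)CC)C[C@@H](O[Si](CC)(CC)CC)CO[Si](CC)(CC)CC | intermediate
13 | (3R,5R)-3-methyl-3,5,6-tris(triethylsilyloxy)hexan-2-one | CC(=O)[C@](C)(O[Si](CC)(CC)CC)C[C@@H](O[Si](CC)(CC)CC)CO[Si](CC)(CC)CC | intermediate
14 | diisopinocampheylboron enolate of 13 (not isolated; configuration of the Ipc ligands not encoded in the SMILES) | C=C(OB(C1CC2CC(C1C)C2(C)C)C1CC2CC(C1C)C2(C)C)[C@](C)(O[Si](CC)(CC)CC)C[C@@H](O[Si](CC)(CC)CC)CO[Si](CC)(CC)CC | intermediate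
15 | (2Z,4S,7R,9R)-4-hydroxy-1-[(4-methoxybenzyl)oxy]-3,7-dimethyl-7,9,10-tris(triethylsilyloxy)dec-2-en-6-one | COc1ccc(COC/C=C(/C)[C@@H](O)CC(=O)[C@](C)(O[Si](CC)(CC)CC)C[C@@H](O[Si](CC)(CC)CC)CO[Si](CC)(CC)CC)cc1 | intermediate
16 | (E)-oxime of 15 | COc1ccc(COC/C=C(/C)[C@@H](O)C/C(=N\O)[C@](C)(O[Si](CC)(CC)CC)C[C@@H](O[Si](CC)(CC)CC)CO[Si](CC)(CC)CC)cc1 | intermediate
17 | (5R)-5-[(Z)-4-[(4-methoxybenzyl)oxy]but-2-en-2-yl]-3-[(2R,4R)-2,4,5-tris(triethylsilyloxy)pentan-2-yl]-4,5-dihydroisoxazole | COc1ccc(COC/C=C(/C)[C@H]2CC(=NO2)[C@](C)(O[Si](CC)(CC)CC)C[C@@H](O[Si](CC)(CC)CC)CO[Si](CC)(CC)CC)cc1 | intermediate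
18 | (2R,4R)-4-[(5R)-5-[(Z)-4-[(4-methoxybenzyl)oxy]but-2-en-2-yl]-4,5-dihydroisoxazol-3-yl]-2,4-bis(triethylsilyloxy)pentanal | COc1ccc(COC/C=C(/C)[C@H]2CC(=NO2)[C@](C)(O[Si](CC)(CC)CC)C[C@@H](O[Si](CC)(CC)CC)C=O)cc1 | intermediate
19 | methyl propiolate | C#CC(=O)OC | starting material
20 | methyl 2-(diisobutylalumanyl)acrylate (vinylalane, not isolated) | C=C([Al](CC(C)C)CC(C)C)C(=O)OC | intermediate
21 | methyl (4R,6R)-3-hydroxy-6-[(5R)-5-[(Z)-4-[(4-methoxybenzyl)oxy]but-2-en-2-yl]-4,5-dihydroisoxazol-3-yl]-2-methylidene-4,6-bis(triethylsilyloxy)heptanoate (C3 epimers) | COc1ccc(COC/C=C(/C)[C@H]2CC(=NO2)[C@](C)(O[Si](CC)(CC)CC)C[C@@H](O[Si](CC)(CC)CC)C(O)C(=C)C(=O)OC)cc1 | intermediate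
22 | methyl (2Z,4R,6R)-2-(bromomethyl)-6-[(5R)-5-[(Z)-4-[(4-methoxybenzyl)oxy]but-2-en-2-yl]-4,5-dihydroisoxazol-3-yl]-4,6-bis(triethylsilyloxy)hept-2-enoate | COc1ccc(COC/C=C(/C)[C@H]2CC(=NO2)[C@](C)(O[Si](CC)(CC)CC)C[C@@H](O[Si](CC)(CC)CC)/C=C(\CBr)C(=O)OC)cc1 | intermediate
23 | methyl (2Z,4R,6R)-2-(bromomethyl)-6-[(5R)-5-[(Z)-4-hydroxybut-2-en-2-yl]-4,5-dihydroisoxazol-3-yl]-4,6-bis(triethylsilyloxy)hept-2-enoate | OC/C=C(/C)[C@H]1CC(=NO1)[C@](C)(O[Si](CC)(CC)CC)C[C@@H](O[Si](CC)(CC)CC)/C=C(\CBr)C(=O)OC | intermediate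
24 | methyl (2Z,4R,6R)-2-(bromomethyl)-6-[(5R)-5-[(Z)-4-oxobut-2-en-2-yl]-4,5-dihydroisoxazol-3-yl]-4,6-bis(triethylsilyloxy)hept-2-enoate | O=C/C=C(/C)[C@H]1CC(=NO1)[C@](C)(O[Si](CC)(CC)CC)C[C@@H](O[Si](CC)(CC)CC)/C=C(\CBr)C(=O)OC | intermediate
25 | allylchromium(III) dichloride derived from 24 (not isolated) | O=C/C=C(/C)[C@H]1CC(=NO1)[C@](C)(O[Si](CC)(CC)CC)C[C@@H](O[Si](CC)(CC)CC)/C=C(\C[Cr](Cl)Cl)C(=O)OC | intermediate
26 | ring-closed 6-hydroxy methyl ester (ten-membered carbocycle, isoxazoline bridge, C7 bearing the 2-(methoxycarbonyl)vinyl group; not isolated) | COC(=O)C(=C)[C@H]1[C@H](O)/C=C(/C)[C@H]2CC(=NO2)[C@](C)(O[Si](CC)(CC)CC)C[C@H]1O[Si](CC)(CC)CC | intermediate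
27 | bis-TES isoxazoline-bridged macrolactone (8,10-bis(triethylsilyl) ether; C1=N–O–C3 bridge; 4Z; 12,6-olide) | C=C1C(=O)O[C@@H]2/C=C(/C)[C@H]3CC(=NO3)[C@](C)(O[Si](CC)(CC)CC)C[C@@H](O[Si](CC)(CC)CC)[C@@H]12 | intermediate
28 | isoxazoline-bridged macrolactone 8,10-diol | C=C1C(=O)O[C@@H]2/C=C(/C)[C@H]3CC(=NO3)[C@](C)(O)C[C@@H](O)[C@@H]12 | intermediate
29 | isovaleric anhydride | CC(C)CC(=O)OC(=O)CC(C)C | starting material
30 | isoxazoline-bridged macrolactone 8-isovalerate | C=C1C(=O)O[C@@H]2/C=C(/C)[C@H]3CC(=NO3)[C@](C)(O)C[C@@H](OC(=O)CC(C)C)[C@@H]12 | intermediate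
31 | C1 β-hydroxy imine of the target (not isolated) | C=C1C(=O)O[C@@H]2/C=C(/C)[C@H](O)CC(=N)[C@](C)(O)C[C@@H](OC(=O)CC(C)C)[C@@H]12 | intermediate
32 | CNP0406522.1 (3R,6R,7R,8R,10R; 4Z) | C=C1C(=O)O[C@@H]2/C=C(/C)[C@H](O)CC(=O)[C@](C)(O)C[C@@H](OC(=O)CC(C)C)[C@@H]12 | target

**Step count**

Total steps: 21. Longest linear sequence: 18 (steps 4–21 from (R)-linalool); steps 1–3 make the enal 5 that joins in step 10.

**Steps most likely to fail**

Step 18. Intermolecular oligomerisation may outrun ring closure, the closed transition state may deliver the cis-fused or the C6/C7-epimeric lactone, or the allylchromium may lose the O8 silyloxy group by reductive 1,4-elimination.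

Step 10. Facial selectivity at C3 may be poor if the reagent-controlled boron enolate is mismatched with the quaternary C10 centre, or enolisation of the hindered ketone may be incomplete. The fallback sets out from ketone 13 and comes back at aldol 15. Ketone 13 would be converted with TMSOTf/Et3N into the trimethylsilyl enol ether of 13 F1. F1 would then be added to enal 5 in a Lewis-base-catalysed enantioselective Mukaiyama aldol reaction (SiCl4, chiral bisphosphoramide catalyst, CH2Cl2, −78 °C). Any (3R)-epimer is a diastereomer of 15 and would be removed by chromatography before oximation.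

Step 21. Heating with the low-valent metal may reduce or isomerise the exocyclic C11=C13 methylene, and the freshly released β-ketol may lose water towards the dienone. The fallback sets out from 30 and comes back at target 32. The methylene would first be masked by conjugate addition of dimethylamine to give the 13-(dimethylamino)-11,13-dihydro adduct of 30 F2 (C11 configuration not assigned). The N–O bond would then be cleaved by hydrogenolysis over Raney nickel with boric acid (MeOH/H2O, rt) to the amino ketol F3. N-methylation with MeI would give the methiodide of the amino ketol F4, and elimination with NaHCO3 regenerates the methylene to give 32.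

**Further compounds**

F1 | step 10 | trimethylsilyl enol ether of 13 | C=C(O[Si](C)(C)C)[C@](C)(O[Si](CC)(CC)CC)C[C@@H](O[Si](CC)(CC)CC)CO[Si](CC)(CC)CC
F2 | step 21 | 13-(dimethylamino)-11,13-dihydro adduct of 30 (C11 not assigned) | CN(C)CC1C(=O)O[C@@H]2/C=C(/C)[C@H]3CC(=NO3)[C@](C)(O)C[C@@H](OC(=O)CC(C)C)[C@@H]12
F3 | step 21 | amino ketol (13-(dimethylamino)-11,13-dihydro-32; C11 not assigned) | CN(C)CC1C(=O)O[C@@H]2/C=C(/C)[C@H](O)CC(=O)[C@](C)(O)C[C@@H](OC(=O)CC(C)C)[C@@H]12
F4 | step 21 | methiodide of the amino ketol (C11 not assigned) | C[N+](C)(C)CC1C(=O)O[C@@H]2/C=C(/C)[C@H](O)CC(=O)[C@](C)(O)C[C@@H](OC(=O)CC(C)C)[C@@H]12.[I-]
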